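**Retrosynthetic overview**

1. The target, 8-(1,1-dimethylallyl)kaempferol, is reached by removing three O-acetyl groups; just before that, zinc returns the vinyl group from a vicinal dibromide, which stores the olefin because a monosubstituted olefin is not expected to survive hot CF3CO2H and a trivalent iodine oxidant.
2. Key disconnection: the C5–O bond of ring A. C5 is the only ring A carbon peri to the C4 carbonyl (O=C4–C4a–C5), so a metal held on that carbonyl reaches C5–H alone and the C5 hydroxyl can be the last oxygen put on the finished flavonol.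
3. A ring A without the C5 oxygen has a single hydroxyl ortho to the acyl carbon, so ring C can close in one sense only; the C8 quaternary carbon then comes from an aromatic Claisen rearrangement of the C7–O prenyl ether, directed to C8 by the C7–C8 bond fixation of the benzopyranone.
4. The 5-deoxyflavonol is assembled from 2,4-dihydroxyacetophenone (prenylated first on its free C4 hydroxyl), and 4-hydroxybenzaldehyde by Claisen–Schmidt condensation and Algar–Flynn–Oyamada oxidation.
5. Ring order: rings A and B are bought, ring C (the pyranone) is formed in step 3, and no ring is formed afterwards.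

Key step: step 7

Assumption: the tetrahydropyranyl acetal carbon and the CHBr carbon of the masked side chain are carried as racemates (the transient dihydroflavonol as its trans racemate); all these centres are gone before the target, which has no stereocentre.

**Step 1**
Reactants: 1 2,4-dihydroxyacetophenone; 2 prenyl bromide (1-bromo-3-methylbut-2-ene)
Product: 3 2-hydroxy-4-(prenyloxy)acetophenone
Conditions: K2CO3, acetone, reflux
Reagents that add atoms: prenyl bromide (2), CC(C)=CCBr
Why: Williamson ether synthesis in which the C2 hydroxyl, hydrogen-bonded to the acetyl oxygen, is much less acidic and nucleophilic, so only the C4 phenoxide is alkylated by the primary allylic bromide.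

**Step 2**
Reactants: 4 4-hydroxybenzaldehyde
Product: 5 4-(tetrahydro-2H-pyran-2-yloxy)benzaldehyde (racemic)
Conditions: 3,4-dihydro-2H-pyran, PPTS (cat.), CH2Cl2, rt
Reagents that add atoms: 3,4-dihydro-2H-pyran, C1=COCCC1
Why: PPTS-catalysed addition of the phenol to the enol ether (tetrahydropyranyl protection) gives a base-stable acetal, needed because a free para-phenoxide would deactivate the aldehyde in the aldol step and the enone in the oxidative cyclisation; the acetal carbon forms as a racemate.

**Step 3**
Reactants: 3 2-hydroxy-4-(prenyloxy)acetophenone; 5 4-(tetrahydro-2H-pyran-2-yloxy)benzaldehyde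
Product: 8 3-hydroxy-7-(prenyloxy)-4'-(tetrahydropyran-2-yloxy)flavone, via chalcone 6 (not isolated), via trans-dihydroflavonol 7 (not isolated)
Conditions: KOH, EtOH, rt; then 30% H2O2, 0 °C to rt; AcOH to pH 6
Reagents that add atoms: hydrogen peroxide, OO
Why: Claisen–Schmidt condensation gives the E-chalcone and alkaline H2O2 then effects the Algar–Flynn–Oyamada reaction, in which the single ortho phenoxide closes ring C on the enone with hydroxylation at C3 and the dihydroflavonol is dehydrogenated in the pot, so its two transient stereocentres are erased; without a 6'-substituent the flavonol rather than the aurone is expected, and the hydroperoxide anion leaves the electron-rich prenyl olefin alone.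

**Step 4**
Reactants: 8 3-hydroxy-7-(prenyloxy)-4'-(tetrahydropyran-2-yloxy)flavone
Product: 9 3,4'-dihydroxy-7-(prenyloxy)flavone
Conditions: p-TsOH·H2O (cat.), MeOH/THF, rt
Reagents that add atoms: none
Why: Acid-catalysed transacetalisation to methanol removes the aryl tetrahydropyranyl ether at room temperature, conditions too mild to ionise the aryl prenyl ether.

**Step 5**
Reactants: 9 3,4'-dihydroxy-7-(prenyloxy)flavone
Product: 12 3,7,4'-triacetoxy-8-(2-methylbut-3-en-2-yl)flavone, via diacetate 10 (not isolated), via C8-allylated phenol 11 (not isolated)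
Conditions: Ac2O, NaOAc, PhNEt2, 100 °C then 190 °C (sealed tube), argon
Reagents that add atoms: acetic anhydride, CC(=O)OC(C)=O
Why: After acetylation of the two free hydroxyls, the aryl prenyl ether undergoes the aromatic Claisen rearrangement ([3,3], allylic inversion) to put the 1,1-dimethylallyl group on C8, favoured over C6 by the higher double-bond character of C7–C8 in the benzopyranone, and acetic anhydride traps the new C7 phenol at once, which should suppress the abnormal Claisen rearrangement and cyclisation onto the olefin.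

**Step 6**
Reactants: 12 3,7,4'-triacetoxy-8-(2-methylbut-3-en-2-yl)flavone
Product: 13 3,7,4'-triacetoxy-8-(3,4-dibromo-2-methylbutan-2-yl)flavone (racemic)
Conditions: Br2, CH2Cl2, −20 °C to 0 °C, dark
Reagents that add atoms: bromine, BrBr
Why: Electrophilic anti addition of bromine to the only isolated olefin (the rings are deactivated by the acetates and the pyranone), with bromide opening the bromonium ion at the unhindered terminal carbon; the CHBr centre forms as a racemate without control, which is harmless because step 8 removes it.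

**Step 7**
Reactants: 13 3,7,4'-triacetoxy-8-(3,4-dibromo-2-methylbutan-2-yl)flavone
Product: 15 3,7,4'-triacetoxy-8-(3,4-dibromo-2-methylbutan-2-yl)-5-hydroxyflavone, via C5 trifluoroacetate 14 (not isolated)
Conditions: [RuCl2(p-cymene)]2 (cat.), PhI(OCOCF3)2, CF3CO2H/(CF3CO)2O, 80 °C; then aq. NaHCO3, rt
Reagents that add atoms: phenyliodine bis(trifluoroacetate), O=C(O[I](OC(=O)C(F)(F)F)c1ccccc1)C(F)(F)F; trifluoroacetic acid (trifluoroacetate pool that supplies the C5 oxygen), OC(=O)C(F)(F)F
Why: A cationic divalent ruthenium trifluoroacetate binds the C4 carbonyl oxygen and cleaves the peri C5–H bond by carboxylate-assisted metalation to a five-membered ruthenacycle (Ru–O=C4–C4a–C5); PhI(OCOCF3)2 oxidises it to a tetravalent ruthenium aryl trifluoroacetate, C–O reductive elimination releases the C5 trifluoroacetate 14 and divalent ruthenium, and mild aqueous base on work-up cleaves that aryl trifluoroacetate to the chelated C5 phenol 15. The closest known reaction type is the ruthenium-catalysed ketone-directed ortho C–H oxygenation of aryl ketones with trivalent iodine oxidants in CF3CO2H/(CF3CO)2O, which has been carried out at C5 of flavones and chromones. No ring is closed and no stereocentre is formed; the racemic CHBr centre of the side chain is untouched. The selectivity needed is C5 over C6 and over the ring B C–H bonds, and chelation secures it: C5–H is the only C–H bond within reach of a metal held on the C4 carbonyl, ring B has no directing group, and the acetates keep all rings electron-poor and stop the C3 oxygen from chelating the metal. The side chain should be inert because the olefin is stored as a vicinal dibromide, which neither CF3CO2H nor the iodine oxidant attacks, and any acetate exchanged for trifluoroacetate in the medium only ends as a phenol that step 9 would free anyway.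

**Step 8**
Reactants: 15 3,7,4'-triacetoxy-8-(3,4-dibromo-2-methylbutan-2-yl)-5-hydroxyflavone
Product: 16 3,7,4'-triacetoxy-5-hydroxy-8-(2-methylbut-3-en-2-yl)flavone
Conditions: Zn dust, AcOH, THF, 0 °C to rt
Reagents that add atoms: none
Why: Zinc-mediated reductive 1,2-elimination of the vicinal dibromide regenerates the olefin, and only the terminal vinyl group can form because the neighbouring carbon is quaternary, while aryl acetates and the chromone are inert to zinc in acetic acid at this temperature.

**Step 9**
Reactants: 16 3,7,4'-triacetoxy-5-hydroxy-8-(2-methylbut-3-en-2-yl)flavone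
Product: 17 3,5,7-trihydroxy-2-(4-hydroxyphenyl)-8-(2-methylbut-3-en-2-yl)-4H-chromen-4-one (target)
Conditions: K2CO3, MeOH, argon, 0 °C to rt; then 1 M HCl to pH 5 at 0 °C
Reagents that add atoms: none
Why: Carbonate-mediated methanolysis (transesterification) of the two aryl acetates and the C3 enol acetate under argon frees the hydroxyls without touching the olefin, and the cold, weakly acidic quench avoids acid-catalysed cyclisation of the C7 hydroxyl onto the 1,1-dimethylallyl group.

**Compound list**

1 | 2,4-dihydroxyacetophenone | CC(=O)c1ccc(O)cc1O | starting material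
2 | prenyl bromide (1-bromo-3-methylbut-2-ene) | CC(C)=CCBr | starting material
3 | 2-hydroxy-4-(prenyloxy)acetophenone | CC(=O)c1ccc(OCC=C(C)C)cc1O | intermediate
4 | 4-hydroxybenzaldehyde | O=Cc1ccc(O)cc1 | starting material
5 | 4-(tetrahydro-2H-pyran-2-yloxy)benzaldehyde (racemic) | O=Cc1ccc(OC2CCCCO2)cc1 | intermediate
6 | (E)-1-[2-hydroxy-4-(prenyloxy)phenyl]-3-[4-(tetrahydropyran-2-yloxy)phenyl]prop-2-en-1-one (not isolated) | O=C(/C=C/c1ccc(OC2CCCCO2)cc1)c1ccc(OCC=C(C)C)cc1O | intermediate
7 | trans-3-hydroxy-7-(prenyloxy)-2-[4-(tetrahydropyran-2-yloxy)phenyl]chroman-4-one (racemic trans, 2R,3R enantiomer drawn, acetal carbon unassigned; not isolated) | O=C1c2ccc(OCC=C(C)C)cc2O[C@H](c2ccc(OC3CCCCO3)cc2)[C@H]1O | intermediate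
8 | 3-hydroxy-7-(prenyloxy)-4'-(tetrahydropyran-2-yloxy)flavone (racemic at the acetal carbon) | O=c1c(O)c(-c2ccc(OC3CCCCO3)cc2)oc2cc(OCC=C(C)C)ccc12 | intermediate
9 | 3,4'-dihydroxy-7-(prenyloxy)flavone | O=c1c(O)c(-c2ccc(O)cc2)oc2cc(OCC=C(C)C)ccc12 | intermediate
10 | 3,4'-diacetoxy-7-(prenyloxy)flavone (not isolated) | CC(=O)Oc1ccc(-c2oc3cc(OCC=C(C)C)ccc3c(=O)c2OC(C)=O)cc1 | intermediate
11 | 3,4'-diacetoxy-7-hydroxy-8-(2-methylbut-3-en-2-yl)flavone (not isolated) | C=CC(C)(C)c1c(O)ccc2c(=O)c(OC(C)=O)c(-c3ccc(OC(C)=O)cc3)oc12 | intermediate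
12 | 3,7,4'-triacetoxy-8-(2-methylbut-3-en-2-yl)flavone | C=CC(C)(C)c1c(OC(C)=O)ccc2c(=O)c(OC(C)=O)c(-c3ccc(OC(C)=O)cc3)oc12 | intermediate
13 | 3,7,4'-triacetoxy-8-(3,4-dibromo-2-methylbutan-2-yl)flavone (racemic) | BrCC(Br)C(C)(C)c1c(OC(C)=O)ccc2c(=O)c(OC(C)=O)c(-c3ccc(OC(C)=O)cc3)oc12 | intermediate
14 | 3,7,4'-triacetoxy-8-(3,4-dibromo-2-methylbutan-2-yl)-5-(trifluoroacetoxy)flavone (racemic; not isolated) | BrCC(Br)C(C)(C)c1c(OC(C)=O)cc(OC(=O)C(F)(F)F)c2c(=O)c(OC(C)=O)c(-c3ccc(OC(C)=O)cc3)oc12 | intermediate
15 | 3,7,4'-triacetoxy-8-(3,4-dibromo-2-methylbutan-2-yl)-5-hydroxyflavone (racemic) | BrCC(Br)C(C)(C)c1c(OC(C)=O)cc(O)c2c(=O)c(OC(C)=O)c(-c3ccc(OC(C)=O)cc3)oc12 | intermediate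
16 | 3,7,4'-triacetoxy-5-hydroxy-8-(2-methylbut-3-en-2-yl)flavone | C=CC(C)(C)c1c(OC(C)=O)cc(O)c2c(=O)c(OC(C)=O)c(-c3ccc(OC(C)=O)cc3)oc12 | intermediate
17 | 3,5,7-trihydroxy-2-(4-hydroxyphenyl)-8-(2-methylbut-3-en-2-yl)-4H-chromen-4-one | C=CC(C)(C)c1c(O)cc(O)c2c(=O)c(O)c(-c3ccc(O)cc3)oc12 | target

**Step count**

Total steps: 9. Longest linear sequence: 8 steps (steps 1 and 3–9 from compound 1, or equally steps 2 and 3–9 from compound 4).

**Steps most likely to fail**

Step 7 (key step). What may go wrong: slow ruthenation at the crowded, weakly basic C4 carbonyl, over-oxidation of the rings once acetates exchange, or solvolytic erosion of the dibromide in the hot acid. The fallback buys the C5 oxygen with ring A and gives up the regiochemical certainty of the 5-deoxy Claisen step. It sets out from 2 and comes back to the route at 17. Commercial kaempferol F1 is peracetylated (Ac2O, pyridine) to kaempferol tetraacetate F2. Thiophenol and imidazole in N-methylpyrrolidone at 0 °C should remove the most labile C7 acetate to give 3,5,4'-triacetoxy-7-hydroxyflavone F3. Compound 2 with K2CO3 in acetone then gives 3,5,4'-triacetoxy-7-(prenyloxy)flavone F4. The conditions of step 5 (Ac2O, NaOAc, PhNEt2, 190 °C) should give 3,5,7,4'-tetraacetoxy-8-(2-methylbut-3-en-2-yl)flavone F5, which would have to be separated from its C6 isomer. K2CO3 in MeOH as in step 9 then gives 17.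

Step 5. What may go wrong: partial migration of the allyl group to C6, or abnormal Claisen rearrangement and cyclisation if acetylation of the new C7 phenol lags behind the rearrangement. The fallback moves the sigmatropic step to the acetophenone, where the chelated C2 hydroxyl fixes the ring bonds so that migration goes to C3, the future C8. It sets out from 3 and comes back at 12. Heating 3 in aqueous ethanol (sealed tube, about 130 °C; water-accelerated Claisen rearrangement) should give 2,4-dihydroxy-3-(2-methylbut-3-en-2-yl)acetophenone F6. Dihydropyran and PPTS give 2-hydroxy-3-(2-methylbut-3-en-2-yl)-4-(tetrahydropyran-2-yloxy)acetophenone F7. F7 and 5 are taken through the one-pot conditions of step 3, by way of the chalcone (E)-1-[2-hydroxy-3-(2-methylbut-3-en-2-yl)-4-(tetrahydropyran-2-yloxy)phenyl]-3-[4-(tetrahydropyran-2-yloxy)phenyl]prop-2-en-1-one F8 and the trans-dihydroflavonol 3-hydroxy-8-(2-methylbut-3-en-2-yl)-7-(tetrahydropyran-2-yloxy)-2-[4-(tetrahydropyran-2-yloxy)phenyl]chroman-4-one F9, to 3-hydroxy-8-(2-methylbut-3-en-2-yl)-7,4'-bis(tetrahydropyran-2-yloxy)flavone F10. p-TsOH in MeOH gives 3,7,4'-trihydroxy-8-(2-methylbut-3-en-2-yl)flavone F11, and Ac2O with pyridine and DMAP gives 12.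

Step 6. What may go wrong: capture of the bromonium ion by the neighbouring aryl ring or by the C7 acetate, leading to skeletal rearrangement or cyclisation, or competing ring bromination. The fallback drops the mask. It sets out from 12 and comes back at 16. Compound 12 itself is treated with [RuCl2(p-cymene)]2 and PhI(OCOCF3)2 in 1,2-dichloroethane containing only a few equivalents of CF3CO2H and (CF3CO)2O, at the lowest temperature at which the catalyst turns over. This gives 3,7,4'-triacetoxy-8-(2-methylbut-3-en-2-yl)-5-(trifluoroacetoxy)flavone F12 and, after aqueous work-up, 16 directly. The olefin is then exposed for a shorter time to a far less acidic medium, at the price of expected partial loss of the vinyl group.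

**Further compounds**

F1 | step 7 | kaempferol | O=c1c(O)c(-c2ccc(O)cc2)oc2cc(O)cc(O)c12
F2 | step 7 | kaempferol tetraacetate (3,5,7,4'-tetraacetoxyflavone) | CC(=O)Oc1ccc(-c2oc3cc(OC(C)=O)cc(OC(C)=O)c3c(=O)c2OC(C)=O)cc1
F3 | step 7 | 3,5,4'-triacetoxy-7-hydroxyflavone | CC(=O)Oc1ccc(-c2oc3cc(O)cc(OC(C)=O)c3c(=O)c2OC(C)=O)cc1
F4 | step 7 | 3,5,4'-triacetoxy-7-(prenyloxy)flavone | CC(=O)Oc1ccc(-c2oc3cc(OCC=C(C)C)cc(OC(C)=O)c3c(=O)c2OC(C)=O)cc1
F5 | step 7 | 3,5,7,4'-tetraacetoxy-8-(2-methylbut-3-en-2-yl)flavone | C=CC(C)(C)c1c(OC(C)=O)cc(OC(C)=O)c2c(=O)c(OC(C)=O)c(-c3ccc(OC(C)=O)cc3)oc12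
F6 | step 5 | 2,4-dihydroxy-3-(2-methylbut-3-en-2-yl)acetophenone | CC(=O)c1ccc(O)c(C(C)(C)C=C)c1O
F7 | step 5 | 2-hydroxy-3-(2-methylbut-3-en-2-yl)-4-(tetrahydropyran-2-yloxy)acetophenone (racemic) | CC(=O)c1ccc(OC2CCCCO2)c(C(C)(C)C=C)c1O
F8 | step 5 | (E)-1-[2-hydroxy-3-(2-methylbut-3-en-2-yl)-4-(tetrahydropyran-2-yloxy)phenyl]-3-[4-(tetrahydropyran-2-yloxy)phenyl]prop-2-en-1-one | O=C(/C=C/c1ccc(OC2CCCCO2)cc1)c1ccc(OC2CCCCO2)c(C(C)(C)C=C)c1O
F9 | step 5 | trans-3-hydroxy-8-(2-methylbut-3-en-2-yl)-7-(tetrahydropyran-2-yloxy)-2-[4-(tetrahydropyran-2-yloxy)phenyl]chroman-4-one (racemic trans, acetal carbons unassigned) | O=C1c2ccc(OC3CCCCO3)c(C(C)(C)C=C)c2O[C@H](c2ccc(OC3CCCCO3)cc2)[C@H]1O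
F10 | step 5 | 3-hydroxy-8-(2-methylbut-3-en-2-yl)-7,4'-bis(tetrahydropyran-2-yloxy)flavone | O=c1c(O)c(-c2ccc(OC3CCCCO3)cc2)oc2c(C(C)(C)C=C)c(OC3CCCCO3)ccc12
F11 | step 5 | 3,7,4'-trihydroxy-8-(2-methylbut-3-en-2-yl)flavone | C=CC(C)(C)c1c(O)ccc2c(=O)c(O)c(-c3ccc(O)cc3)oc12
F12 | step 6 | 3,7,4'-triacetoxy-8-(2-methylbut-3-en-2-yl)-5-(trifluoroacetoxy)flavone | C=CC(C)(C)c1c(OC(C)=O)cc(OC(=O)C(F)(F)F)c2c(=O)c(OC(C)=O)c(-c3ccc(OC(C)=O)cc3)oc12
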